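All constants are made up; the rest is arithmetic.

Free catalyst is what you watch in these vessels, which get the same charges and differ in how the substrate meets it.

| flask | substrate | free catalyst | time | remark |
|---|---|---|---|---|
| Saturday's | 0.11 M (fed, over 2.00 h) | 2.2 mM | 2.0 h | all but substrate at the start; substrate goes in evenly over 2.00 h, the run ends at 2.0 h |
| Wednesday's | 0.11 M | 2.2 mM |  | a single well-mixed tank run continuously and read at steady state, 2.0 h in it on average |
| Sunday's | 0.11 M | 2.2 mM | 2.0 h | a closed flask charged with all of it at once and left for 2.0 h |

    substrate + free catalyst → free catalyst + target (k1 = 2300 /M/h)
    substrate → side product (k2 = 15 /h)
    free catalyst → spent catalyst A (k3 = 0.34 /h)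
    2 free catalyst → spent catalyst B (k4 = 120 /M/h)

- the set-up with the highest share of target in all that became target or side product, at the outlet or at the end ("none" if the first two lie within 2 percentage points) (Saturday's / Wednesday's / Sunday's / none)
- share of target in all that became target or side product, at the outlet or at the end, Saturday's
- share of target in all that became target or side product, at the outlet or at the end, Wednesday's
- share of target in all that became target or side product, at the outlet or at the end, Sunday's

- where a step has two of a species, its rate is k times that concentration squared, and two are used at each turn
- the stated concentrations are those of everything mixed, before any reaction; amounts are the same in each set-up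
- the feed brings no volume worth counting
- run time (Saturday's): 2.0 h

Both substrate steps are first order in substrate, so the momentary share of target, the selectivity, depends on free catalyst. The break-even catalyst, the level at which both steps run equally fast, is the side-step constant over the catalytic constant: 6.52 mM. The momentary share is then catalyst / (catalyst + break-even).

In Sunday's flask, the substrate half-life by both substrate steps together at the charged catalyst, 2.07 min, is far shorter than the catalyst's initial decay time of 1.15 h, so I take the charged level and get 25.2%.

In Saturday's feed, the substrate half-life by the side step alone, 2.8 min, is far shorter than the 2.00 h of dosing, so each portion splits at the catalyst of its moment. Integrating both catalyst losses gives 1.08 mM at 1.00 h and 0.631 mM at the end. Simpson's rule then averages the share to 15.2%.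

In Wednesday's tank, the steady balance of catalyst gives 1.02 mM, hence 13.5%.

The forecast names Sunday's, with 14.9% for Saturday's, 13.5% for Wednesday's and 24.4% for Sunday's, slightly below my Sunday figure. Its ground for Sunday's flask: “its substrate is gone within minutes while the catalyst is still fresh”.

The simulation gives Sunday's, with 14.9%, 13.5% and 24.4% in that order.

Now take Saturday's feed with 8.8 × 10⁻⁴ M of free catalyst. Against the same break-even catalyst, the share starts at 11.9%. Catalyst reckoned as before falls to 0.531 mM at 1.00 h and 0.341 mM at the end, so the averaged share is 7.83%. The neighbour flask gives 7.71%, about half of Saturday's, with 3.2% of its substrate charge left at the end.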